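**Remarks on the chemistry (assumptions)**

- The target has no stereocentre and no stereogenic axis, so it is achiral. There is no enantiomer to select, and the route needs no stereocontrol beyond alkene geometry in intermediates.
- The trivial name is read as "...-5-methoxybibenzyl" (ring A C1 carries the CH2CH2 bridge to the 3-hydroxyphenyl ring); this agrees with the SMILES.
- Atom mapping of diene, ynone and cycloaddition product showed no constitutional error. One point is tightened: the diene must be the (3Z) isomer (benzylic CH2 on the same side as the C3 methoxy, pointing away from the ketene-acetal terminus), because only this isomer can reach the s-cis conformation. The C1=C2 geometry is immaterial.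

## Structural features

The target is a bibenzyl. Ring A is joined through a CH2–CH2 chain at C1 to a 3-hydroxyphenyl ring, and carries 4-hydroxybenzyl groups at C2 and C6, a free hydroxyl at C3, hydrogen at C4 and a methoxy group at C5. The four benzene rings are linked only by sp3 methylene or ethylene units; there is no fused or bridged ring and no stereocentre. Ring A is pentasubstituted, with three different carbon substituents side by side (C6, C1, C2) next to two meta-related oxygens that differ only by O-methylation. The fragile groups are the four electron-rich phenols, which are prone to air oxidation and to quinone-methide formation at the hydroxybenzyl CH2 positions under acid or oxidants, so they are best unveiled only in the last step. The real difficulty is regiochemical: substitution on a preformed resorcinol ring cannot tell C2 and C6 from C4, nor O3 from O5. The key step avoids this by treating C3(OH)–C4(H)–C5(OMe)–C6(benzyl) as a 1,3-dioxygenated four-carbon diene and C1–C2 as an alkyne. The C2 benzylic carbon is held at the ketone level, so it polarises the alkyne and is later reduced to CH2.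

## Logic of the disconnections

**21 ⇒ 18.** The C2 benzylic CH2 is traced back to a C=O and the three outer phenols to benzyl ethers. The carbonyl is what activates and polarises the dienophile, and the benzyl ethers keep every intermediate free of acidic OH. All four groups fall to hydrogen over palladium, so the endgame is one operation. The forward step must take a hindered, hydrogen-bonded diaryl ketone fully to CH2 without touching the arene rings.

**18 ⇒ 8 + 16 (through 17).** Ring A is cut at C6–C1 and C3–C2. This splits the pentasubstituted ring into two acyclic partners of similar size, and every substituent position, including the O3/O5 difference (silyl versus methyl), is fixed by connectivity. The forward step needs a regioselective [4+2] addition between a 4-substituted diene and an internal ynone, and aromatisation of 17 with the silyl group, not the methyl group, lost from oxygen.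

**8 ⇒ 6.** The O–Si bond is cut. The diene is simply the silylated γ-dienolate of an enol-ether ester, so no carbon skeleton changes. The forward step needs γ-deprotonation, O-silylation and the (3Z) geometry.

**6 ⇒ 4.** The enol O–CH3 bond is cut, which returns a β-keto ester. This methyl group becomes the C5 methoxy of the target, so the O3/O5 distinction is made here on a small molecule. The forward step needs O- rather than C-methylation.

**4 ⇒ 1 + 2.** The C4–C5 bond of the pentanoate is cut (the future C6–CH2 benzyl link is made one carbon away from the ring). Both pieces are catalogue compounds. The forward step needs alkylation at the terminal (γ) carbon only, which the dianion provides.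

**16 ⇒ 14 + 15.** The acyl–alkyne C–C bond is cut. This gives a terminal alkyne and an aroyl chloride and reaches the ketone oxidation level directly. The forward step needs a mild coupling that does not isomerise the ynone.

**14 ⇒ 10 + 11.** The bond between the benzylic and the propargylic carbon is cut. This leaves a benzylic bromide and a three-carbon propargyl anion equivalent. The forward step needs propargyl (not allenyl) selectivity, which the silyl cap on 11 provides.

**10 ⇒ 9.** The C–Br bond is cut back to the benzylic alcohol, a routine activation.

## Other disconnections considered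

**Alternative 1:** The cut is made on a preformed ring A, at the C1–Cα bridge bond and the C2–aroyl bond. Forward, fluoride would release the aryne from 3,5-dimethoxy-2-(trimethylsilyl)phenyl triflate A3. The enolate of methyl 3-[4-(benzyloxy)phenyl]-3-oxopropanoate A2 would add through carbon at the aryne carbon remote from the flanking methoxy, the aryl anion would close onto the ketone, and the four-membered alkoxide would reopen to the arylacetate A1.
- In its favour: two adjacent C–C bonds form in one mild step, which equals the chosen key step in bonds formed. The regiochemistry from the methoxy-distorted aryne is as predictable as the polar cycloaddition, also an equal point. The aroyl group lands ortho to a methoxy that chelation-controlled demethylation could later free selectively, so O3/O5 can be told apart.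
- Against it: ring A already exists, so C6 is still C–H in A1. The second 4-oxybenzyl group would have to enter by electrophilic benzylation, where C4 (between two oxygens) competes with C6. The acetate arm is one carbon and one aryl group short of the bridge and needs a reduce/aryl-metal addition/deoxygenate sequence. A3 itself takes several steps.
- Comparison: A1 fixes two of the three contiguous carbon substituents, whereas the chosen plan fixes all three and both oxygens. Step economy is clearly worse and one regiochemically open step remains.

**Alternative 2:** The cut is at the two aryl–CH2 bonds (C2, C6) and the C1–Cα bond. Forward, 1-(benzyloxy)-3-iodo-5-methoxybenzene A5, two equivalents of 2 and 1-(benzyloxy)-3-ethenylbenzene A6 would combine under palladium/norbornene catalysis (double ortho C–H alkylation, then ipso Heck termination) to the stilbene A4.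
- In its favour: three C–C bonds in one step, the highest convergence of all the plans. The endgame is better than the chosen one, since hydrogenation of an alkene plus four benzyl ethers is easier than removing a diaryl ketone. The sequence would be about three steps shorter, which is a real advantage in step economy.
- Against it: both ortho C–H positions of A5 are flanked by an alkoxy group, and palladacycle formation at such buttressed positions is the known weak point of this chemistry. A benzylic chloride can add to palladium(0) directly and enter Heck or homocoupling pathways. Four components must be ordered correctly on one metal. A5 has to come from a symmetrical resorcinol-type iodide by a statistical mono-alkylation.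
- Comparison: no ring is built and the oxygen pattern is bought with a statistical step, whereas the cycloaddition sets it by connectivity. Mechanistically the selectivity rests on relative rates at one catalyst, not on intrinsic polarity, so it is the shorter but less predictable plan.

**Alternative 3:** The cut is at C2–C1 and C4–C5 of a non-aromatic ring A. Forward, the potassium enolate of 4-[4-(benzyloxy)phenyl]butan-2-one A8 would add through its substituted α-carbon to methyl (E)-2-[4-(benzyloxy)benzyl]-5-[3-(benzyloxy)phenyl]pent-2-enoate A9, and the methyl-side enolate would then acylate on the ester to give the 1,3-dione A7.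
- In its favour: cheap reagents and no sensitive diene. It exploits the mirror symmetry of ring A's carbon skeleton: because A7 is symmetrical, its methyl enol ether A10 is a single constitution, and dehydrogenation of A10 would give the tribenzyl ether of 21 (the compound called F4 below) with OH and OMe already differentiated. There is no ketone to remove at the end, which is a better endgame than the chosen one. The step count is about equal.
- Against it: a ketone enolate adding to an α,β-disubstituted enoate is a sluggish and reversible Michael step. The enolate regiochemistry (methylene versus methyl) decides between A7 and an isomeric 2-benzyl dione. Dehydrogenation of a hindered, fully substituted cyclohexenone in the presence of three benzyl ethers is not trivial.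
- Comparison: ring construction is comparable in concept, but the bond-forming step has weaker driving force and weaker regiocontrol than the matched diene/ynone pair, and aromatisation requires a separate oxidation instead of occurring spontaneously.

Key step: step 7

## Route

**Step 1**
Reactants: 1 methyl acetoacetate; 2 4-(benzyloxy)benzyl chloride
Product: 4 methyl 5-[4-(benzyloxy)phenyl]-3-oxopentanoate, via acetoacetate dianion 3 (not isolated)
Conditions: NaH, THF, 0 °C; n-BuLi, 0 °C; 2, 0 °C to rt; 1 M HCl
Reagents that add atoms: none
Why: Weiler dianion alkylation; the more basic terminal (γ) carbanion of the 1,3-dianion is alkylated by the reactive benzylic chloride, while the α-position stays protected as the enolate until the quench.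

**Step 2**
Reactants: 4 methyl 5-[4-(benzyloxy)phenyl]-3-oxopentanoate
Product: 6 methyl (2E)-5-[4-(benzyloxy)phenyl]-3-methoxypent-2-enoate, via dimethyl ketal 5 (not isolated)
Conditions: HC(OMe)3, cat. H2SO4, MeOH, rt; then cat. TsOH, toluene, 110 °C (−MeOH)
Reagents that add atoms: trimethyl orthoformate, COC(OC)OC; methanol, CO
Why: Acid-catalysed ketalisation of the ketone carbonyl followed by elimination of methanol into conjugation with the ester, the standard preparation of β-methoxy enoates; this gives O-methylation only, and the conjugated E isomer is the thermodynamic product.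

**Step 3**
Reactants: 6 methyl (2E)-5-[4-(benzyloxy)phenyl]-3-methoxypent-2-enoate
Product: 8 (3Z)-5-[4-(benzyloxy)phenyl]-1,3-dimethoxy-1-(trimethylsilyloxy)penta-1,3-diene, via lithium dienolate 7 (not isolated)
Conditions: LDA, THF, −78 °C; TMSCl, −78 °C to rt; pentane, filtration under argon; used crude
Reagents that add atoms: chlorotrimethylsilane, C[Si](C)(C)Cl
Why: Kinetic γ-deprotonation of the vinylogous ester and O-silylation of the dienolate by the hard silyl chloride, the usual Brassard-diene preparation; the C5 substituent should turn away from the ester terminus during deprotonation (allylic strain), which gives the (3Z) geometry needed for the s-cis conformer.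

**Step 4**
Reactants: 9 3-(benzyloxy)benzyl alcohol
Product: 10 1-(benzyloxy)-3-(bromomethyl)benzene
Conditions: PBr3, CH2Cl2, 0 °C
Reagents that add atoms: phosphorus tribromide, BrP(Br)Br
Why: Conversion of a primary benzylic alcohol to the bromide through its phosphite ester (SN2); the aryl benzyl ether tolerates the brief, cold, mildly acidic conditions.

**Step 5**
Reactants: 10 1-(benzyloxy)-3-(bromomethyl)benzene; 11 trimethyl(prop-1-yn-1-yl)silane
Product: 14 1-(benzyloxy)-3-(but-3-yn-1-yl)benzene, via lithiated silylpropyne 12 (not isolated), via silylated butyne 13 (not isolated)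
Conditions: 11, n-BuLi, THF, −78 °C; 10, −78 °C to rt; then cat. K2CO3, MeOH, rt
Reagents that add atoms: none
Why: SN2 alkylation of the silyl-capped propargyl anion at its CH2 terminus (the silyl group suppresses the allenyl pathway) by a benzylic bromide, then base-catalysed methanolysis of the C(sp)–Si bond to the terminal alkyne.

**Step 6**
Reactants: 14 1-(benzyloxy)-3-(but-3-yn-1-yl)benzene; 15 4-(benzyloxy)benzoyl chloride
Product: 16 1-[4-(benzyloxy)phenyl]-5-[3-(benzyloxy)phenyl]pent-2-yn-1-one
Conditions: PdCl2(PPh3)2 (2 mol%), CuI (4 mol%), Et3N, THF, rt; chromatography to remove phosphine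
Reagents that add atoms: none
Why: Acyl Sonogashira coupling (oxidative addition of the aroyl chloride, transmetalation from the copper acetylide, reductive elimination) gives the ynone directly at room temperature with no redox adjustment.

**Step 7**
Reactants: 8 (3Z)-5-[4-(benzyloxy)phenyl]-1,3-dimethoxy-1-(trimethylsilyloxy)penta-1,3-diene (2 equiv); 16 1-[4-(benzyloxy)phenyl]-5-[3-(benzyloxy)phenyl]pent-2-yn-1-one
Product: 18 [4-(benzyloxy)phenyl]{3-[4-(benzyloxy)benzyl]-2-{2-[3-(benzyloxy)phenyl]ethyl}-6-hydroxy-4-methoxyphenyl}methanone, via cyclohexadiene cycloadduct 17 (not isolated)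
Conditions: toluene, 110 °C, sealed tube; then 1 M HCl, THF, rt
Reagents that add atoms: none
Why: This is a thermal normal-electron-demand Diels–Alder reaction between the electron-rich vinylogous silyl ketene acetal and the electron-poor ynone, the reaction type known for Brassard- and Chan-type dienes with acetylenic ketones and esters. The bond from the diene's C4 terminus (largest HOMO coefficient, future C6) to the ynone β-carbon (largest LUMO coefficient, future C1) should form ahead of the bond from the ketene-acetal carbon (future C3) to the α-carbon (future C2), so the addition is asynchronous but gives both ring bonds in one event. Ring A closes in the [4+2] mode as the six-membered 1,4-cyclohexadiene 17. Adduct 17 holds a mixed methyl silyl ketal at C3 and a doubly allylic hydrogen at C6, so 1,4-elimination of methanol (or ketal collapse to the dienone and enolisation) aromatises the ring, and the acid work-up cleaves the O–Si bond. Because silicon leaves from oxygen and the methyl group cannot, C3 emerges as OH (hydrogen-bonded to the new aroyl group) and C5 keeps its OMe. The two sp3 centres of 17 are erased on aromatisation, so no stereocontrol is needed. The selectivity required is regiochemical only; it is secured by the matched polarity of the partners (two oxygen donors on the diene, one carbonyl acceptor on the alkyne) and by the (3Z) geometry that lets the diene reach s-cis with its CH2Ar group outside. The excess of 8 covers its thermal and hydrolytic loss, and phosphine-free 16 avoids ynone isomerisation.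

**Step 8**
Reactants: 18 [4-(benzyloxy)phenyl]{3-[4-(benzyloxy)benzyl]-2-{2-[3-(benzyloxy)phenyl]ethyl}-6-hydroxy-4-methoxyphenyl}methanone
Product: 21 2,4-bis(4-hydroxybenzyl)-3-[2-(3-hydroxyphenyl)ethyl]-5-methoxyphenol (3,3'-dihydroxy-2,6-bis(p-hydroxybenzyl)-5-methoxybibenzyl), via debenzylated hydroxy ketone 19 (not isolated), via benzhydrol 20 (not isolated)
Conditions: H2 (4 bar), 10% Pd/C, EtOH–AcOH, cat. HCl, 40 °C
Reagents that add atoms: none
Why: Palladium-catalysed hydrogenolysis removes the three O-benzyl groups, and in acidic medium reduces the diaryl ketone through the benzhydrol, whose C–O bond is doubly benzylic and activated by ortho- and para-hydroxyl groups, to the CH2; the target has no other reducible group under these conditions.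

## Compound list

1 | methyl acetoacetate | COC(=O)CC(C)=O | starting material
2 | 4-(benzyloxy)benzyl chloride | ClCc1ccc(OCc2ccccc2)cc1 | starting material
3 | lithium sodium dianion of methyl acetoacetate | [Li+].[Na+].C=C([O-])C=C([O-])OC | intermediate (not isolated)
4 | methyl 5-[4-(benzyloxy)phenyl]-3-oxopentanoate | COC(=O)CC(=O)CCc1ccc(OCc2ccccc2)cc1 | intermediate
5 | methyl 5-[4-(benzyloxy)phenyl]-3,3-dimethoxypentanoate | COC(=O)CC(OC)(OC)CCc1ccc(OCc2ccccc2)cc1 | intermediate (not isolated)
6 | methyl (2E)-5-[4-(benzyloxy)phenyl]-3-methoxypent-2-enoate | CO/C(CCc1ccc(OCc2ccccc2)cc1)=C/C(=O)OC | intermediate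
7 | lithium (3Z)-5-[4-(benzyloxy)phenyl]-1,3-dimethoxypenta-1,3-dien-1-olate | [Li+].COC([O-])=C/C(OC)=C/Cc1ccc(OCc2ccccc2)cc1 | intermediate (not isolated)
8 | (3Z)-5-[4-(benzyloxy)phenyl]-1,3-dimethoxy-1-(trimethylsilyloxy)penta-1,3-diene | COC(O[Si](C)(C)C)=C/C(OC)=C/Cc1ccc(OCc2ccccc2)cc1 | intermediate (key-step precursor)
9 | 3-(benzyloxy)benzyl alcohol | OCc1cccc(OCc2ccccc2)c1 | starting material
10 | 1-(benzyloxy)-3-(bromomethyl)benzene | BrCc1cccc(OCc2ccccc2)c1 | intermediate
11 | trimethyl(prop-1-yn-1-yl)silane | CC#C[Si](C)(C)C | starting material
12 | (3-lithioprop-1-yn-1-yl)trimethylsilane | [Li]CC#C[Si](C)(C)C | intermediate (not isolated)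
13 | {4-[3-(benzyloxy)phenyl]but-1-yn-1-yl}trimethylsilane | C[Si](C)(C)C#CCCc1cccc(OCc2ccccc2)c1 | intermediate (not isolated)
14 | 1-(benzyloxy)-3-(but-3-yn-1-yl)benzene | C#CCCc1cccc(OCc2ccccc2)c1 | intermediate
15 | 4-(benzyloxy)benzoyl chloride | O=C(Cl)c1ccc(OCc2ccccc2)cc1 | starting material
16 | 1-[4-(benzyloxy)phenyl]-5-[3-(benzyloxy)phenyl]pent-2-yn-1-one | O=C(C#CCCc1cccc(OCc2ccccc2)c1)c1ccc(OCc2ccccc2)cc1 | intermediate (key-step precursor)
17 | [4-(benzyloxy)phenyl]{3-[4-(benzyloxy)benzyl]-2-{2-[3-(benzyloxy)phenyl]ethyl}-4,6-dimethoxy-6-(trimethylsilyloxy)cyclohexa-1,4-dien-1-yl}methanone (diastereomer mixture) | COC1=CC(OC)(O[Si](C)(C)C)C(C(=O)c2ccc(OCc3ccccc3)cc2)=C(CCc2cccc(OCc3ccccc3)c2)C1Cc1ccc(OCc2ccccc2)cc1 | intermediate (not isolated)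
18 | [4-(benzyloxy)phenyl]{3-[4-(benzyloxy)benzyl]-2-{2-[3-(benzyloxy)phenyl]ethyl}-6-hydroxy-4-methoxyphenyl}methanone | COc1cc(O)c(C(=O)c2ccc(OCc3ccccc3)cc2)c(CCc2cccc(OCc3ccccc3)c2)c1Cc1ccc(OCc2ccccc2)cc1 | intermediate (key-step product)
19 | (4-hydroxyphenyl){6-hydroxy-3-(4-hydroxybenzyl)-2-[2-(3-hydroxyphenyl)ethyl]-4-methoxyphenyl}methanone | COc1cc(O)c(C(=O)c2ccc(O)cc2)c(CCc2cccc(O)c2)c1Cc1ccc(O)cc1 | intermediate (not isolated)
20 | 2-[hydroxy(4-hydroxyphenyl)methyl]-4-(4-hydroxybenzyl)-3-[2-(3-hydroxyphenyl)ethyl]-5-methoxyphenol (racemic) | COc1cc(O)c(C(O)c2ccc(O)cc2)c(CCc2cccc(O)c2)c1Cc1ccc(O)cc1 | intermediate (not isolated)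
21 | 2,4-bis(4-hydroxybenzyl)-3-[2-(3-hydroxyphenyl)ethyl]-5-methoxyphenol | COc1cc(O)c(Cc2ccc(O)cc2)c(CCc2cccc(O)c2)c1Cc1ccc(O)cc1 | target

## Step count and least certain steps

Total step count: 8. Longest linear sequence: 5 steps (1 → 2 → 3 → 7 → 8, or 4 → 5 → 6 → 7 → 8).

**Step 7 (key step).** The most likely failure is a cycloaddition that is too slow: both new bonds are made at substituted carbons, and meanwhile the diene is consumed by hydrolysis or silyl transfer, or the reaction drifts to a stepwise conjugate addition that stops at open-chain adducts. The fallback moves the aryl ketone out of the dienophile. It sets out from 14, which is lithiated and formylated (n-BuLi, then DMF, buffered quench) to 5-[3-(benzyloxy)phenyl]pent-2-ynal F1, a smaller and more electrophilic dienophile. Cycloaddition of F1 with 8 and acid work-up should give 3-[4-(benzyloxy)benzyl]-2-{2-[3-(benzyloxy)phenyl]ethyl}-6-hydroxy-4-methoxybenzaldehyde F2 with the same polarity-controlled regiochemistry. Addition of commercial 4-(benzyloxy)phenylmagnesium bromide (excess, THF, 0 °C) then gives 2-{[4-(benzyloxy)phenyl](hydroxy)methyl}-4-[4-(benzyloxy)benzyl]-3-{2-[3-(benzyloxy)phenyl]ethyl}-5-methoxyphenol F3. Hydrogenolysis of F3 over Pd/C removes the doubly benzylic hydroxyl and the three benzyl groups and rejoins the route at 21.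

**Step 8.** The most likely failure is incomplete reduction of the hindered, chelated carbonyl, with debenzylation finished but the sequence stalled at the ketone stage; forcing conditions would then risk ring saturation. The fallback separates the two tasks. It sets out from 18, which is deoxygenated by ionic hydrogenation (Et3SiH, TFA, CH2Cl2, 0 °C to rt; the diarylcarbenium ion is stabilised by the para-benzyloxy and the ortho-hydroxy/para-methoxy rings) to 2,4-bis[4-(benzyloxy)benzyl]-3-{2-[3-(benzyloxy)phenyl]ethyl}-5-methoxyphenol F4. Plain hydrogenolysis of F4 (H2, Pd/C, EtOAc–MeOH, rt) returns to the route at 21.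

**Step 3.** The most likely failures are C-silylation or hydrolysis of the ketene acetal during isolation, and formation of the C3=C4 isomer that cannot adopt the s-cis conformation. The fallback uses a bis-silyloxy diene and restores the methyl ether afterwards. It sets out from 4, which is silylated (TMSCl, Et3N) to methyl (2Z)-5-[4-(benzyloxy)phenyl]-3-(trimethylsilyloxy)pent-2-enoate F5. Treatment with LDA and TMSCl gives (3Z)-5-[4-(benzyloxy)phenyl]-1-methoxy-1,3-bis(trimethylsilyloxy)penta-1,3-diene F6. Cycloaddition of F6 with 16 and acid work-up should give [4-(benzyloxy)phenyl]{3-[4-(benzyloxy)benzyl]-2-{2-[3-(benzyloxy)phenyl]ethyl}-4,6-dihydroxyphenyl}methanone F7. Methylation with one equivalent of MeI and K2CO3 in acetone should occur at the non-chelated hydroxyl only (the ortho-hydroxy ketone is protected by its hydrogen bond) and returns to the route at 18.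

**Step 5.** The most likely failures are alkylation of the ambident propargyl/allenyl anion through its silicon-bearing carbon, and homocoupling of the benzylic bromide after halogen–metal exchange. The fallback builds the alkyne from an aldehyde. It sets out from 10, which alkylates the lithium enolate of ethyl acetate (LDA, THF/DMPU, −78 °C) to ethyl 3-[3-(benzyloxy)phenyl]propanoate F8. DIBAL-H at −78 °C gives 3-[3-(benzyloxy)phenyl]propanal F9, and Ohira–Bestmann homologation (dimethyl (1-diazo-2-oxopropyl)phosphonate, K2CO3, MeOH) returns to the route at 14.

**Step 6.** The most likely failures are oxidative dimerisation of the alkyne, and amine- or phosphine-promoted isomerisation of the ynone to an allenyl or dienyl ketone. The fallback forms the C–C bond at the alcohol level. It sets out from 14, which is lithiated (n-BuLi, THF, −78 °C) and added to 4-(benzyloxy)benzaldehyde to give 1-[4-(benzyloxy)phenyl]-5-[3-(benzyloxy)phenyl]pent-2-yn-1-ol F10. Oxidation of F10 with MnO2 in CH2Cl2 returns to the route at 16.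

## Further compounds

F1 | step 7 | 5-[3-(benzyloxy)phenyl]pent-2-ynal | O=CC#CCCc1cccc(OCc2ccccc2)c1
F2 | step 7 | 3-[4-(benzyloxy)benzyl]-2-{2-[3-(benzyloxy)phenyl]ethyl}-6-hydroxy-4-methoxybenzaldehyde | COc1cc(O)c(C=O)c(CCc2cccc(OCc3ccccc3)c2)c1Cc1ccc(OCc2ccccc2)cc1
F3 | step 7 | 2-{[4-(benzyloxy)phenyl](hydroxy)methyl}-4-[4-(benzyloxy)benzyl]-3-{2-[3-(benzyloxy)phenyl]ethyl}-5-methoxyphenol (racemic) | COc1cc(O)c(C(O)c2ccc(OCc3ccccc3)cc2)c(CCc2cccc(OCc3ccccc3)c2)c1Cc1ccc(OCc2ccccc2)cc1
F4 | step 8 | 2,4-bis[4-(benzyloxy)benzyl]-3-{2-[3-(benzyloxy)phenyl]ethyl}-5-methoxyphenol | COc1cc(O)c(Cc2ccc(OCc3ccccc3)cc2)c(CCc2cccc(OCc3ccccc3)c2)c1Cc1ccc(OCc2ccccc2)cc1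
F5 | step 3 | methyl (2Z)-5-[4-(benzyloxy)phenyl]-3-(trimethylsilyloxy)pent-2-enoate | COC(=O)/C=C(\O[Si](C)(C)C)CCc1ccc(OCc2ccccc2)cc1
F6 | step 3 | (3Z)-5-[4-(benzyloxy)phenyl]-1-methoxy-1,3-bis(trimethylsilyloxy)penta-1,3-diene | COC(O[Si](C)(C)C)=C/C(O[Si](C)(C)C)=C/Cc1ccc(OCc2ccccc2)cc1
F7 | step 3 | [4-(benzyloxy)phenyl]{3-[4-(benzyloxy)benzyl]-2-{2-[3-(benzyloxy)phenyl]ethyl}-4,6-dihydroxyphenyl}methanone | Oc1cc(O)c(C(=O)c2ccc(OCc3ccccc3)cc2)c(CCc2cccc(OCc3ccccc3)c2)c1Cc1ccc(OCc2ccccc2)cc1
F8 | step 5 | ethyl 3-[3-(benzyloxy)phenyl]propanoate | CCOC(=O)CCc1cccc(OCc2ccccc2)c1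
F9 | step 5 | 3-[3-(benzyloxy)phenyl]propanal | O=CCCc1cccc(OCc2ccccc2)c1
F10 | step 6 | 1-[4-(benzyloxy)phenyl]-5-[3-(benzyloxy)phenyl]pent-2-yn-1-ol (racemic) | OC(C#CCCc1cccc(OCc2ccccc2)c1)c1ccc(OCc2ccccc2)cc1
A1 | alternative 1 | methyl 2-[2-(4-benzyloxybenzoyl)-3,5-dimethoxyphenyl]acetate | COC(=O)Cc1cc(OC)cc(OC)c1C(=O)c1ccc(OCc2ccccc2)cc1
A2 | alternative 1 | methyl 3-[4-(benzyloxy)phenyl]-3-oxopropanoate | COC(=O)CC(=O)c1ccc(OCc2ccccc2)cc1
A3 | alternative 1 | 3,5-dimethoxy-2-(trimethylsilyl)phenyl trifluoromethanesulfonate | COc1cc(OC)c([Si](C)(C)C)c(OS(=O)(=O)C(F)(F)F)c1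
A4 | alternative 2 | 1-(benzyloxy)-2,4-bis[4-(benzyloxy)benzyl]-3-[(E)-2-[3-(benzyloxy)phenyl]ethenyl]-5-methoxybenzene | COc1cc(OCc2ccccc2)c(Cc2ccc(OCc3ccccc3)cc2)c(/C=C/c2cccc(OCc3ccccc3)c2)c1Cc1ccc(OCc2ccccc2)cc1
A5 | alternative 2 | 1-(benzyloxy)-3-iodo-5-methoxybenzene | COc1cc(I)cc(OCc2ccccc2)c1
A6 | alternative 2 | 1-(benzyloxy)-3-ethenylbenzene | C=Cc1cccc(OCc2ccccc2)c1
A7 | alternative 3 | 4,6-bis[4-(benzyloxy)benzyl]-5-{2-[3-(benzyloxy)phenyl]ethyl}cyclohexane-1,3-dione (diastereomer mixture) | O=C1CC(=O)C(Cc2ccc(OCc3ccccc3)cc2)C(CCc2cccc(OCc3ccccc3)c2)C1Cc1ccc(OCc2ccccc2)cc1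
A8 | alternative 3 | 4-[4-(benzyloxy)phenyl]butan-2-one | CC(=O)CCc1ccc(OCc2ccccc2)cc1
A9 | alternative 3 | methyl (E)-2-[4-(benzyloxy)benzyl]-5-[3-(benzyloxy)phenyl]pent-2-enoate | COC(=O)/C(Cc1ccc(OCc2ccccc2)cc1)=C/CCc1cccc(OCc2ccccc2)c1
A10 | alternative 3 | 4,6-bis[4-(benzyloxy)benzyl]-5-{2-[3-(benzyloxy)phenyl]ethyl}-3-methoxycyclohex-2-en-1-one (diastereomer mixture) | COC1=CC(=O)C(Cc2ccc(OCc3ccccc3)cc2)C(CCc2cccc(OCc3ccccc3)c2)C1Cc1ccc(OCc2ccccc2)cc1
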